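**Retrosynthetic overview**
1. Magnone B (9) ⇐ dithiane-masked ketone 8; the epimerisable α-keto centre is unveiled last.
2. The THF ring (the only ring formed) ⇐ triol 7, by C2–O closure through the trimethoxybenzylic cation, which places the aryl group trans to both neighbours.
3. Triol 7 ⇐ LiAlH4 reduction of lactone-acetal 6; both ring termini become CH2OH and the menthol auxiliary is expelled.
4. Lactone 6 ⇐ one-pot Michael/aldol of lithiated dithiane 3, chiral butenolide 4 and 3,4,5-trimethoxybenzaldehyde 5; the acetal centre of 4 sets both backbone stereocentres.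
5. A trans-α,β-disubstituted lactone maps onto the 3,4-cis THF; the purchased butenolide ring is sacrificial.

**Assumptions**
- The target is (2S,3R,4R): aryl trans to CH2OH, CH2OH cis to the aroyl group, as read from the SMILES.
- (5R)-5-(l-Menthyloxy)-2(5H)-furanone (4) is taken as a catalogue compound; if not, it is two steps from furfural and l-menthol.
- The carbinol centre in 6 and 7 is carried as an epimer mixture, because step 4 re-sets it.

**Route**

Step 1
Reactants: 1, 3,4-dimethoxybenzaldehyde; 2, 1,3-propanedithiol
Product: 3, 2-(3,4-dimethoxyphenyl)-1,3-dithiane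
Conditions: BF3·OEt2 (0.2 eq), CH2Cl2, 0 °C → rt
Reagents that add atoms: 1,3-propanedithiol (2), SCCCS
Why: Lewis-acid dithioacetalisation gives the Corey–Seebach acyl-anion precursor, which will survive LiAlH4 and mild acid later.

Step 2
Reactants: 3, 2-(3,4-dimethoxyphenyl)-1,3-dithiane; 4, (5R)-5-[(1R,2S,5R)-menthyloxy]furan-2(5H)-one; 5, 3,4,5-trimethoxybenzaldehyde
Product: 6, (3S,4R,5R)-4-[2-(3,4-dimethoxyphenyl)-1,3-dithian-2-yl]-3-[hydroxy(3,4,5-trimethoxyphenyl)methyl]-5-[(1R,2S,5R)-menthyloxy]dihydrofuran-2(3H)-one (carbinol epimers)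
Conditions: 3, n-BuLi, THF, −78 → −20 °C; then 4, −78 °C; then 5, −78 °C; AcOH quench at −78 °C
Reagents that add atoms: none beyond reactants 3, 4 and 5
Why: Tandem Corey–Seebach Michael addition/aldol: the dithiane anion adds 1,4 anti to the menthyloxy group (sets C4 = R), and the lactone enolate takes the aldehyde trans to the new C4 substituent (sets C3 = S).

Step 3
Reactants: 6, the lactone-acetal adduct
Product: 7, (2R,3R)-2-[2-(3,4-dimethoxyphenyl)-1,3-dithian-2-yl]-3-[hydroxy(3,4,5-trimethoxyphenyl)methyl]butane-1,4-diol (carbinol epimers)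
Conditions: LiAlH4 (4 eq), THF, 0 °C → rt; Rochelle-salt work-up
Reagents that add atoms: none (hydride only; (−)-menthol is released)
Why: Hydride reduction of the lactone-acetal (pseudo-ester) takes both the carbonyl and the acetal carbon to CH2OH via the transient aldehydes, without touching the two backbone stereocentres, the dithiane or the aryl ethers.

Step 4
Reactants: 7, the triol
Product: 8, [(2S,3R,4R)-4-[2-(3,4-dimethoxyphenyl)-1,3-dithian-2-yl]-2-(3,4,5-trimethoxyphenyl)oxolan-3-yl]methanol
Conditions: CSA (0.2 eq), CH2Cl2 (0.02 M), 0 °C → rt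
Reagents that add atoms: none (loss of H2O)
Why: Acid-catalysed SN1 cycloetherification: the p-methoxy-stabilised benzylic cation is trapped by the CH2OH next to the dithianyl carbon (the other CH2OH could only give an oxetane). Both carbinol epimers converge on the 2S product, with the aryl group on the face opposite both the CH2OH and dithianyl groups, and reversible ionisation reinforces this.

Step 5
Reactants: 8, the dithiane-masked THF
Product: 9, Magnone B, (3,4-dimethoxyphenyl)[(3R,4R,5S)-4-(hydroxymethyl)-5-(3,4,5-trimethoxyphenyl)oxolan-3-yl]methanone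
Conditions: Hg(ClO4)2·3H2O (2.5 eq), CaCO3 (5 eq), THF/H2O 5:1, 0 °C → rt
Reagents that add atoms: water, O
Why: Thiophilic Hg(II)-assisted dithioacetal hydrolysis releases the aryl ketone; the CaCO3 buffer and low temperature are chosen to avoid epimerising the cis α-keto centre, and no new stereocentre is formed.

**Compound list**
1 | 3,4-dimethoxybenzaldehyde | COc1ccc(C=O)cc1OC | starting material
2 | 1,3-propanedithiol | SCCCS | starting material
3 | 2-(3,4-dimethoxyphenyl)-1,3-dithiane | COc1ccc(C2SCCCS2)cc1OC | intermediate
4 | (5R)-5-[(1R,2S,5R)-menthyloxy]furan-2(5H)-one | O=C1C=C[C@H](O[C@@H]2C[C@H](C)CC[C@H]2C(C)C)O1 | starting material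
5 | 3,4,5-trimethoxybenzaldehyde | COc1cc(C=O)cc(OC)c1OC | starting material
6 | (3S,4R,5R)-dithianyl aldol lactone-acetal (carbinol epimers) | O=C1[C@H](C(O)c2cc(OC)c(OC)c(OC)c2)[C@@H](C2(SCCCS2)c2ccc(OC)c(OC)c2)[C@H](O[C@@H]2C[C@H](C)CC[C@H]2C(C)C)O1 | intermediate
7 | (2R,3R)-dithianyl triol (carbinol epimers) | OC[C@H](C(O)c1cc(OC)c(OC)c(OC)c1)[C@@H](C1(SCCCS1)c1ccc(OC)c(OC)c1)CO | intermediate
8 | [(2S,3R,4R)-4-(2-aryl-1,3-dithian-2-yl)-2-(3,4,5-trimethoxyphenyl)oxolan-3-yl]methanol | OC[C@H]1[C@@H](C2(SCCCS2)c2ccc(OC)c(OC)c2)CO[C@@H]1c1cc(OC)c(OC)c(OC)c1 | intermediate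
9 | Magnone B | COc1ccc(C(=O)[C@H]2CO[C@H](c3cc(OC)c(OC)c(OC)c3)[C@H]2CO)cc1OC | target

**Totals**
Total steps: 5. Longest linear sequence: 5 (1 → 3 → 6 → 7 → 8 → 9).

**Steps most likely to fail, with fallbacks**
1. Step 2 (incomplete enolate trapping or retro-aldol on work-up). Fallback: isolate the protonated Michael adduct, re-enolise with LDA and C-acylate with 3,4,5-trimethoxybenzoyl chloride instead of doing an aldol. The resulting β-keto lactone is reduced by LiAlH4 to the same triol 7, since the carbinol configuration does not matter.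
2. Step 4 (E1 dehydration to the styrene, or sulfur participation, in place of clean ether formation). Fallback: switch to a quinone-methide closure. Use 4-(TBS-oxy)-3,5-dimethoxybenzaldehyde in step 2; after reduction, TBAF unveils the p-hydroxybenzyl alcohol, which cyclises via the p-quinone methide under near-neutral conditions, and the phenol is then methylated (MeI, K2CO3) before dithiane removal.
3. Step 5 (C4 epimerisation, or the cis CH2OH trapping the thionium ion as a bicyclic O,S-ketal). Fallback: silylate the primary alcohol of 8 (TBSCl, imidazole), unmask the ketone oxidatively (PhI(OCOCF3)2, aq. MeCN, 0 °C), then remove the TBS group with HF·pyridine under non-basic conditions.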